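A one-step world keeps simple books: each starting material that reacts meets one coupling partner and becomes target, at a rate proportional to c(starting material) × c(coupling partner).

| setting | spring | midnight | autumn | noon | dawn |
|---|---|---|---|---|---|
| starting material | 150 mM | 60.0 mM | 300 mM | 150 mM | 150 mM |
| coupling partner | 375 mM | 285 mM | 375 mM | 1100 mM | 375 mM |
| time |  |  |  |  | 8.2 min |

| run | time / min | [target] / mM |
|---|---|---|
| spring run | 0.59 | 18.0 |
| spring run | 1.2 | 32.1 |
| spring run | 1.8 | 44.9 |
| spring run | 2.3 | 51.9 |
| spring run | 2.9 | 59.6 |
| spring run | 3.5 | 66.9 |
| spring run | 4.1 | 72.2 |
| midnight run | 0.59 | 5.8 |
| midnight run | 1.2 | 10.4 |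
| midnight run | 1.8 | 13.5 |
| midnight run | 2.3 | 17.5 |
| midnight run | 2.9 | 21.0 |
| midnight run | 3.5 | 23.6 |
| midnight run | 4.1 | 26.2 |
| autumn run | 0.59 | 33.3 |
| autumn run | 1.2 | 59.6 |
| autumn run | 1.8 | 79.0 |
| autumn run | 2.3 | 91.9 |
| autumn run | 2.9 | 104.4 |
| autumn run | 3.5 | 114.0 |
| autumn run | 4.1 | 122.2 |
| noon run | 0.59 | 49.3 |
| noon run | 1.2 | 80.3 |
| noon run | 1.8 | 100.0 |
| noon run | 2.3 | 110.5 |
| noon run | 2.9 | 118.0 |
| noon run | 3.5 | 123.2 |
| noon run | 4.1 | 125.8 |

(readings scatter by 0.4 mM)

- Overall: starting material + coupling partner -> target.
- Constant volume, constant temperature.
- A reading of a species includes what of it is bound.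
- "The second partner" is coupling partner.
- An order is taken over about fifteen percent of the charge, up and down.

1. order of the initial rate in [starting material], near the charge of the spring run, the rate being that where two percent of its starting material are target (one fixed amount of target, the same in the runs compared)
2. order of the initial rate in [coupling partner], near the charge of the spring run, the rate being that where two percent of its starting material are target
3. target in the dawn run at 8.2 min, as a share of the starting material charged

In the spring run, starting material is the limiting reagent, at 150 mM against 375 mM of coupling partner. The first interval makes target at 30.5 mM/min, around 9.00 mM made. The last two intervals together give 10.5 mM/min, around 65.9 mM made. Debiting both concentrations by the target made, the one-step books allow 15.4 mM/min there, so the spring run is slower than those books allow.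

A plainer entry follows. A straight line through these two points has rate falling by 0.352 /min per unit of target made. The reach, the target at which that line of rate against target made meets zero, is 95.8 mM. This line thus credits target in the spring run with 63.9 % of the charge, as an estimate, and 54.2 mM of starting material stand outside this entry. On such a line the gap to the reach shrinks exponentially at 0.352 /min. The dawn run repeats the spring charge, so this reckoning puts it at 60.3 % at 8.2 min.

First-interval readings, taken at unequal amounts of target, give rough orders. Autumn, with twice the starting material of spring, reads as order 0.888 in starting material. Noon against spring reads as 0.936 in coupling partner.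

The forecast gives 0.9 and 1 for these orders and 60 % for dawn, on its own grounds: “That points to a reversible step”.

The flask runs by this scheme:

    2 coupling partner ⇌ reagent dimer, settled at all times (36.80 /M)
    starting material + reagent dimer → target + coupling partner (1.470 /M/min)
    2 starting material → homo dimer (0.2754 /M/min)
    target → decomposed product (0.01746 /min)

The dawn run gives 61.4 %, with orders 1.0 and 1.1. The spring run reaches half of its starting material as target at 4.45 min, where the reach and its slope put 4.35 min. The scheme has no return from target to starting material, and starting material also leaves as homo dimer; the reach stays a reading of the curve, not an equilibrium. In the midnight run, the same two rates, 9.83 mM/min and 4.33 mM/min, slope 0.266 /min, give a reach of 39.9 mM and half its charge as target at 5.24 min, against 5.20 min in the flask.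

The numbers in the tables are simulated with made-up constants; scatter was added.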